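**Retrosynthetic overview**
- The target is unmasked last by one basic, palladium-mediated removal of three O-allyl groups together with ester saponification; the aryl ketone comes from DDQ oxidation of the ring B benzylic CH2.
- The hexasubstituted aromatic ring C is made by a four-to-six ring expansion: a rhodium-catalysed union of a ring B cyclohexenyl boronate with a squarate-derived cyclobutenedione.
- The boronate comes from a 2,2,3-trisubstituted cyclohexanone, whose two stereocentres are set in one pot by asymmetric copper-catalysed isopropenyl conjugate addition and anti enolate methylation.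
- The small pieces are cyclohexenone and methyl acrylate (enone), and squaric acid, allyl alcohol and isopropylmagnesium chloride (cyclobutenedione).
- Ring order: ring B is present from the start as cyclohexenone; ring C is formed last.

Assumption: the descriptors read from the SMILES are (1R,2S) in tetrahydronaphthalene numbering (isopropenyl trans to the quaternary methyl, cis to the propanoic acid chain); in step 4 the ligand antipode that delivers this series is used.

**Step 1**
Reactants: 1 squaric acid (3,4-dihydroxycyclobut-3-ene-1,2-dione); 2 allyl alcohol (prop-2-en-1-ol; two equivalents are incorporated)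
Product: 3 3,4-bis(prop-2-en-1-yloxy)cyclobut-3-ene-1,2-dione (diallyl squarate)
Conditions: 2 (10 equiv), toluene, reflux, Dean–Stark, 16 h
Reagents that add atoms: prop-2-en-1-ol (the second equivalent of 2), C=CCO
Why: Azeotropic double esterification of the vinylogous diacid with two equivalents of allyl alcohol and loss of two waters (the standard route to dialkyl squarates), with allyl chosen because it can later be removed without acid, which the isopropenyl group would not survive.

**Step 2**
Reactants: 3 diallyl squarate; 4 isopropylmagnesium chloride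
Product: 6 3-(prop-2-en-1-yloxy)-4-(propan-2-yl)cyclobut-3-ene-1,2-dione, via hydroxycyclobutenone adduct 5 (not isolated)
Conditions: 4 (1.05 equiv), THF, −78 °C; then 6 M HCl, 0 °C → rt
Reagents that add atoms: water, O (becomes the new ring carbonyl oxygen; the tertiary hydroxyl leaves as water)
Why: Grignard 1,2-addition to one squarate carbonyl followed by acid-catalysed allylic transposition with loss of allyl alcohol, the standard squarate-to-3-alkyl-4-alkoxycyclobutenedione sequence.

**Step 3**
Reactants: 7 cyclohex-2-en-1-one; 8 methyl acrylate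
Product: 9 methyl 3-(6-oxocyclohex-1-en-1-yl)propanoate
Conditions: DBU (1.5 equiv), 4-methoxyphenol (1 mol%), neat, sealed tube, 150–185 °C
Reagents that add atoms: none
Why: DBU-mediated cross Rauhut–Currier-type α-alkylation, in which conjugate addition of DBU to the enone gives an enolate that adds to the acrylate and proton transfer/β-elimination of DBU restores the enone.

**Step 4**
Reactants: 9 methyl 3-(6-oxocyclohex-1-en-1-yl)propanoate; 10 isopropenylmagnesium bromide (prop-1-en-2-ylmagnesium bromide); 11 iodomethane
Product: 13 methyl 3-[(1R,6S)-1-methyl-2-oxo-6-(prop-1-en-2-yl)cyclohexyl]propanoate, via bromomagnesium enolate 12 (not isolated)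
Conditions: 10 (1.3 equiv, slow addition), Cu(OTf)2 (3 mol%), the appropriate enantiomer of trans-4,5-diphenyl-1,3-bis(2,4,6-trimethylbenzyl)-4,5-dihydro-1H-imidazol-3-ium chloride (4 mol%), Et2O, −30 °C; then 11 (5 equiv), DMPU, −30 °C → rt
Reagents that add atoms: none
Why: Copper/N-heterocyclic carbene-catalysed asymmetric conjugate addition of a Grignard reagent to an α-substituted cyclohexenone sets the isopropenyl-bearing centre (S) under ligand control, and the regiodefined magnesium enolate is then methylated anti to the pseudoaxial isopropenyl group, which sets the quaternary centre (R; methyl trans to isopropenyl, ester chain cis).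

**Step 5**
Reactants: 13 methyl 3-[(1R,6S)-1-methyl-2-oxo-6-(prop-1-en-2-yl)cyclohexyl]propanoate
Product: 14 methyl 3-[(1R,6S)-1-methyl-6-(prop-1-en-2-yl)-2-(trifluoromethanesulfonyloxy)cyclohex-2-en-1-yl]propanoate
Conditions: KN(SiMe3)2 (1.1 equiv), THF, −78 °C; PhNTf2 (1.2 equiv), −78 → 0 °C; 1 M HCl wash
Reagents that add atoms: N-phenylbis(trifluoromethanesulfonimide) (PhNTf2), O=S(=O)(N(c1ccccc1)S(=O)(=O)C(F)(F)F)C(F)(F)F
Why: Kinetic enolate O-triflation, where the ketone can enolise only away from the quaternary carbon and is far more acidic than the ester, so one enol triflate forms and neither stereocentre is touched.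

**Step 6**
Reactants: 14 enol triflate
Product: 15 methyl 3-[(1R,6S)-1-methyl-6-(prop-1-en-2-yl)-2-(4,4,5,5-tetramethyl-1,3,2-dioxaborolan-2-yl)cyclohex-2-en-1-yl]propanoate
Conditions: B2pin2 (1.1 equiv), PdCl2(PPh3)2 (3 mol%), PPh3 (6 mol%), KOPh (1.5 equiv), toluene, 50 °C
Reagents that add atoms: bis(pinacolato)diboron (B2pin2), CC1(C)OB(OC1(C)C)B1OC(C)(C)C(C)(C)O1
Why: Miyaura borylation of a cycloalkenyl triflate (oxidative addition to zerovalent palladium, transmetalation from phenoxide-activated diboron, reductive elimination), which tolerates the ester and the isopropenyl group.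

**Step 7**
Reactants: 15 alkenyl boronate; 6 3-(prop-2-en-1-yloxy)-4-(propan-2-yl)cyclobut-3-ene-1,2-dione
Product: 17 methyl 3-[(1R,2S)-1-methyl-6-(propan-2-yl)-2-(prop-1-en-2-yl)-5,7,8-tris(prop-2-en-1-yloxy)-1,2,3,4-tetrahydronaphthalen-1-yl]propanoate, via hydroquinone 16 (not isolated)
Conditions: [Rh(OH)(cod)]2 (3 mol%), 1,4-dioxane/H2O 10:1, 35 °C, Ar; then evaporate, allyl bromide (3 equiv), K2CO3 (4 equiv), DMF, 50 °C
Reagents that add atoms: allyl bromide (3-bromoprop-1-ene; two equivalents are incorporated), C=CCBr
Why: Proposed new method: boron-to-rhodium transmetalation gives an alkenyl complex of monovalent rhodium that adds 1,2 to the ketone-like carbonyl of 6 (the one next to the allyloxy carbon), the strained rhodium cyclobutenolate undergoes β-carbon (acyl) elimination, and the acyl–rhodium closes the six-membered ring by intramolecular 1,4-addition to the dienone just formed before protonolysis and tautomerisation give hydroquinone 16, a stepwise organometallic four-to-six ring expansion that builds ring C at 35 °C, well below the temperature of the thermal rearrangement of such adducts (cleavage of the other ring bond of the alkoxide would give an isomeric catechol that is allylated to the same 17), the closest known reaction types being rhodium-catalysed addition of organoboron reagents to cyclobutanones with ring opening by β-carbon elimination and the thermal Moore ring expansion of 4-alkenyl-4-hydroxycyclobutenones, after which Williamson O-allylation in the same flask protects the air-sensitive hydroquinone and no stereocentre is involved.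

**Step 8**
Reactants: 17 tris-allyl ether
Product: 18 methyl 3-[(1R,2S)-1-methyl-4-oxo-6-(propan-2-yl)-2-(prop-1-en-2-yl)-5,7,8-tris(prop-2-en-1-yloxy)-1,2,3,4-tetrahydronaphthalen-1-yl]propanoate
Conditions: DDQ (2.3 equiv), 1,4-dioxane/H2O 9:1, 0 °C → rt
Reagents that add atoms: water, O
Why: DDQ benzylic oxidation, in which hydride abstraction from the only ring CH2 that is para to an allyloxy group gives a stabilised benzylic cation that water traps and DDQ oxidises again to the aryl ketone, while the other benzylic ring carbon is quaternary, the isopropyl methine C–H lies in the arene plane and neither stereocentre adjoins the cation.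

**Step 9**
Reactants: 18 tris-allyl keto ester
Product: 19 3-[(1R,2S)-5,7,8-trihydroxy-1-methyl-4-oxo-6-(propan-2-yl)-2-(prop-1-en-2-yl)-1,2,3,4-tetrahydronaphthalen-1-yl]propanoic acid
Conditions: Pd(PPh3)4 (5 mol%), K2CO3 (8 equiv), degassed MeOH/H2O 5:1, 50 °C, Ar; then 1 M HCl to pH 3, 0 °C, ascorbic acid
Reagents that add atoms: water, O
Why: Tsuji–Trost-type deallylation (π-allyl formation from the three aryl allyl ethers, allyl transfer to methoxide) runs together with carbonate saponification of the methyl ester, so all four protecting groups are removed under basic, acid-free conditions that leave the isopropenyl group, the ketone and both stereocentres (neither is α to the carbonyl) untouched.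

**Compound list**
1 | squaric acid (3,4-dihydroxycyclobut-3-ene-1,2-dione) | O=C1C(O)=C(O)C1=O | starting material
2 | allyl alcohol (prop-2-en-1-ol) | C=CCO | starting material
3 | 3,4-bis(prop-2-en-1-yloxy)cyclobut-3-ene-1,2-dione | C=CCOC1=C(OCC=C)C(=O)C1=O | intermediate
4 | isopropylmagnesium chloride | CC(C)[Mg]Cl | starting material
5 | 4-hydroxy-4-(propan-2-yl)-2,3-bis(prop-2-en-1-yloxy)cyclobut-2-en-1-one (racemic hydroxycyclobutenone adduct) | CC(C)C1(O)C(OCC=C)=C(OCC=C)C1=O | intermediate
6 | 3-(prop-2-en-1-yloxy)-4-(propan-2-yl)cyclobut-3-ene-1,2-dione | CC(C)C1=C(OCC=C)C(=O)C1=O | intermediate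
7 | cyclohex-2-en-1-one | O=C1C=CCCC1 | starting material
8 | methyl acrylate | C=CC(=O)OC | starting material
9 | methyl 3-(6-oxocyclohex-1-en-1-yl)propanoate | COC(=O)CCC1=CCCCC1=O | intermediate
10 | isopropenylmagnesium bromide | C=C(C)[Mg]Br | starting material
11 | iodomethane | CI | starting material
12 | methyl 3-[(6S)-2-[(bromomagnesio)oxy]-6-(prop-1-en-2-yl)cyclohex-1-en-1-yl]propanoate (bromomagnesium enolate) | C=C(C)[C@@H]1CCCC(O[Mg]Br)=C1CCC(=O)OC | intermediate
13 | methyl 3-[(1R,6S)-1-methyl-2-oxo-6-(prop-1-en-2-yl)cyclohexyl]propanoate | C=C(C)[C@@H]1CCCC(=O)[C@]1(C)CCC(=O)OC | intermediate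
14 | methyl 3-[(1R,6S)-1-methyl-6-(prop-1-en-2-yl)-2-(trifluoromethanesulfonyloxy)cyclohex-2-en-1-yl]propanoate | C=C(C)[C@@H]1CCC=C(OS(=O)(=O)C(F)(F)F)[C@]1(C)CCC(=O)OC | intermediate
15 | methyl 3-[(1R,6S)-1-methyl-6-(prop-1-en-2-yl)-2-(4,4,5,5-tetramethyl-1,3,2-dioxaborolan-2-yl)cyclohex-2-en-1-yl]propanoate | C=C(C)[C@@H]1CCC=C(B2OC(C)(C)C(C)(C)O2)[C@]1(C)CCC(=O)OC | intermediate
16 | methyl 3-[(1R,2S)-5,8-dihydroxy-1-methyl-6-(propan-2-yl)-2-(prop-1-en-2-yl)-7-(prop-2-en-1-yloxy)-1,2,3,4-tetrahydronaphthalen-1-yl]propanoate (hydroquinone) | C=C(C)[C@@H]1CCc2c(O)c(C(C)C)c(OCC=C)c(O)c2[C@]1(C)CCC(=O)OC | intermediate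
17 | methyl 3-[(1R,2S)-1-methyl-6-(propan-2-yl)-2-(prop-1-en-2-yl)-5,7,8-tris(prop-2-en-1-yloxy)-1,2,3,4-tetrahydronaphthalen-1-yl]propanoate | C=C(C)[C@@H]1CCc2c(OCC=C)c(C(C)C)c(OCC=C)c(OCC=C)c2[C@]1(C)CCC(=O)OC | intermediate
18 | methyl 3-[(1R,2S)-1-methyl-4-oxo-6-(propan-2-yl)-2-(prop-1-en-2-yl)-5,7,8-tris(prop-2-en-1-yloxy)-1,2,3,4-tetrahydronaphthalen-1-yl]propanoate | C=C(C)[C@@H]1CC(=O)c2c(OCC=C)c(C(C)C)c(OCC=C)c(OCC=C)c2[C@]1(C)CCC(=O)OC | intermediate
19 | 3-[(1R,2S)-5,7,8-trihydroxy-1-methyl-4-oxo-6-(propan-2-yl)-2-(prop-1-en-2-yl)-1,2,3,4-tetrahydronaphthalen-1-yl]propanoic acid | C=C(C)[C@@H]1CC(=O)c2c(O)c(C(C)C)c(O)c(O)c2[C@]1(C)CCC(=O)O | target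

**Step count and risk**
Total steps: 9. Longest linear sequence: 7 (steps 3–9, from 7 to 19); the two-step squarate branch (steps 1–2) joins at step 7.

Three steps most likely to fail:

Step 7 (the new rhodium cascade). The alkenyl–rhodium may protodeboronate, add without ring opening, or be too hindered by the neighbouring quaternary carbon. The fallback uses the known two-stage Moore sequence, sets out from triflate 14 (with dione 6) and comes back at 17. Triflate 14 is coupled with 6 under Nozaki–Hiyama–Kishi conditions (CrCl2 4 equiv, NiCl2 2 mol%, DMF, 25 °C; the organochromium species tolerates the ester and attacks the ketone-like carbonyl). This gives methyl 3-[(1R,6S)-2-[1-hydroxy-4-oxo-3-(propan-2-yl)-2-(prop-2-en-1-yloxy)cyclobut-2-en-1-yl]-1-methyl-6-(prop-1-en-2-yl)cyclohex-2-en-1-yl]propanoate F1 as a mixture of carbinol epimers. F1 is heated in p-xylene at 130 °C (thermal ring opening to the vinylketene and 6π ring closure) to give hydroquinone 16, which is allylated (allyl bromide, K2CO3, DMF, 50 °C) to 17.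

Step 4 (asymmetric conjugate addition/methylation). Copper/carbene-catalysed additions of this kind are established for alkyl Grignard reagents; an alkenyl Grignard on an ester-bearing α-substituted enone may give low ee or conversion. The fallback gives up asymmetric catalysis, sets out from enone 9 and comes back at 13. Achiral copper catalysis (CuBr·SMe2 5 mol%, isopropenylmagnesium bromide, THF, −40 °C) gives the racemic bromomagnesium enolate F2, which is methylated (iodomethane, DMPU) with the same anti selectivity to the racemic trans-keto ester F3. Preparative chiral SFC on an amylose tris(3,5-dimethylphenylcarbamate) phase then delivers the (1R,6S)-enantiomer 13 and leaves its antipode behind.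

Step 3 (DBU cross-coupling at high temperature). Acrylate oligomerisation or double alkylation may erode the yield. The fallback replaces the organocatalytic coupling by a halogenation/cross-coupling pair, sets out from cyclohexenone 7 and comes back at 9. Iodination of 7 (I2, pyridine/CH2Cl2, 0 °C → rt) gives 2-iodocyclohex-2-en-1-one F4. Negishi coupling of F4 with (3-methoxy-3-oxopropyl)zinc bromide F5 (made from methyl 3-bromopropanoate, Zn dust and LiCl in THF) under PdCl2(dppf) (3 mol%, THF, 40 °C) gives 9.

**Further compounds**
F1 | step 7 | methyl 3-[(1R,6S)-2-[1-hydroxy-4-oxo-3-(propan-2-yl)-2-(prop-2-en-1-yloxy)cyclobut-2-en-1-yl]-1-methyl-6-(prop-1-en-2-yl)cyclohex-2-en-1-yl]propanoate (carbinol epimers) | C=C(C)[C@@H]1CCC=C(C2(O)C(OCC=C)=C(C(C)C)C2=O)[C@]1(C)CCC(=O)OC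
F2 | step 4 | racemic bromomagnesium enolate (12 plus its enantiomer) | C=C(C)[C@@H]1CCCC(O[Mg]Br)=C1CCC(=O)OC.C=C(C)[C@H]1CCCC(O[Mg]Br)=C1CCC(=O)OC
F3 | step 4 | racemic trans-keto ester (13 plus its enantiomer) | C=C(C)[C@@H]1CCCC(=O)[C@]1(C)CCC(=O)OC.C=C(C)[C@H]1CCCC(=O)[C@@]1(C)CCC(=O)OC
F4 | step 3 | 2-iodocyclohex-2-en-1-one | O=C1CCCC=C1I
F5 | step 3 | (3-methoxy-3-oxopropyl)zinc bromide | COC(=O)CC[Zn]Br
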